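**Plan**
1. The retrosynthesis cuts the two furanone bonds C1–C2 and O–C3 together. This turns the bridged carbocycle into a ten-membered macrolactone in which C1 is esterified to the C15 oxygen and C3 is an acetyl group on C4.
2. The feature that allows this is the C15H2OH group on C4, which is 1,3 to C3. In the lactone the C2 methyl lies six atoms from C1 (C2–C3–C4–C15–O–C1, Baker–Venkataraman geometry), so enolate attack moves C1 from oxygen to carbon, frees the CH2OH of the target, and leaves the C10 tertiary OH to close the furanone on C3.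
3. Further cuts, in order: C3–C4 (acyl Stille on a vinylstannane from alkyne trans-hydrostannation), O15–C1 (macrolactonization), the O8 crotonate, C7–C8 (zinc Barbier reaction of an alpha-(bromomethyl)butenolide with an aldehyde), C7=C11 (ring-closing metathesis), C9–C10 (Mukaiyama aldol to a pyruvate).
4. Forward ring order: butenolide, then alpha-methylene butyrolactone, then ten-membered lactone, then in one operation the ten-membered carbocycle and the 3(2H)-furanone.
5. Stereochemistry: C6 from a Sharpless kinetic resolution; C7 and C8 relayed from C6 through the chair-like Barbier transition state; C10 from a copper–bis(oxazoline)-catalysed aldol; C4=C5 geometry from trans-hydrostannation and a retentive Stille coupling.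

Key step: step 15

Remark: germacrane numbering is used for all carbons that end up in the target (C1 ketone carbon, C2 furanone CH, C3 furanone O–C=, C4=C5 with C15H2OH on C4, C6 lactone O–CH, C7, C8 crotonate CH, C9H2, C10 bearing C14H3, C11=C13H2, C12 lactone C=O); the target SMILES is read as 6S,7S,8R,10R.

**Route**

Step 1
Reactants: 1 tert-butyldimethyl(prop-2-yn-1-yloxy)silane; 2 acrolein
Product: 3 rac-6-[(tert-butyldimethylsilyl)oxy]hex-1-en-4-yn-3-ol
Conditions: n-BuLi, THF, −78 °C; then 2, −78 °C; aq. NH4Cl
Reagents that add atoms: none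
Why: 1,2-addition of a lithium acetylide to acrolein is a standard route to alkynyl vinyl carbinols; the new centre (C6) is formed racemic.

Step 2
Reactants: 3 rac-6-[(tert-butyldimethylsilyl)oxy]hex-1-en-4-yn-3-ol
Product: 4 (3R)-6-[(tert-butyldimethylsilyl)oxy]hex-1-en-4-yn-3-ol
Conditions: Ti(OiPr)4 (0.2 equiv), D-(−)-diisopropyl tartrate (0.24 equiv), t-BuOOH (0.6 equiv), 4 Å molecular sieves, CH2Cl2, −20 °C, stopped just past half conversion
Reagents that add atoms: none
Why: Sharpless kinetic resolution of a secondary allylic alcohol; with the D-tartrate the S enantiomer (alkynyl group on the face opposite to oxygen delivery) should be epoxidized much faster, so the R carbinol (C6) is recovered.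

Step 3
Reactants: 4 (3R)-6-[(tert-butyldimethylsilyl)oxy]hex-1-en-4-yn-3-ol; 5 2-(bromomethyl)prop-2-enoic acid
Product: 6 (3R)-6-[(tert-butyldimethylsilyl)oxy]hex-1-en-4-yn-3-yl 2-(bromomethyl)prop-2-enoate
Conditions: DCC, DMAP (5 mol%), CH2Cl2, 0 °C
Reagents that add atoms: none
Why: Steglich esterification acylates the carbinol oxygen with retention at C6; low temperature and a catalytic amount of DMAP should spare the allylic bromide.

Step 4
Reactants: 6 (3R)-6-[(tert-butyldimethylsilyl)oxy]hex-1-en-4-yn-3-yl 2-(bromomethyl)prop-2-enoate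
Product: 7 (5R)-3-(bromomethyl)-5-{3-[(tert-butyldimethylsilyl)oxy]prop-1-yn-1-yl}furan-2(5H)-one
Conditions: second-generation Grubbs catalyst RuCl2(=CHPh)(H2IMes)(PCy3) (5 mol%), toluene, 80 °C, argon stream
Reagents that add atoms: none
Why: ring-closing metathesis of an allyl 2-substituted acrylate to a butenolide forms the C7=C11 bond under neutral conditions, so the base-labile C6 centre of the 5-alkynylbutenolide never meets a base; the hindered alkyne cannot reach the carbene in a ring of workable size.

Step 5
Reactants: 8 S-ethyl ethanethioate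
Product: 9 {[1-(ethylsulfanyl)ethenyl]oxy}trimethylsilane
Conditions: LDA, THF, −78 °C; then TMSCl
Reagents that add atoms: chlorotrimethylsilane C[Si](C)(C)Cl
Why: kinetic enolization of the thioester and O-silylation give the silyl ketene thioacetal needed for the Mukaiyama aldol.

Step 6
Reactants: 9 {[1-(ethylsulfanyl)ethenyl]oxy}trimethylsilane; 10 tert-butyl 2-oxopropanoate
Product: 12 tert-butyl (2R)-4-(ethylsulfanyl)-2-hydroxy-2-methyl-4-oxobutanoate, via trimethylsilyl ether 11 (not isolated)
Conditions: Cu(OTf)2 (10 mol%), 2,2'-(propane-2,2-diyl)bis[(4R)-4-tert-butyl-4,5-dihydro-1,3-oxazole] (11 mol%), THF, −78 °C; then 1 M HCl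
Reagents that add atoms: none
Why: catalytic enantioselective Mukaiyama aldol addition to a pyruvate ester, in which the pyruvate chelates the divalent copper centre through both carbonyl oxygens and the tert-butyl groups of the ligand shield one ketone face; the R,R ligand is chosen to give the R tertiary carbinol (C10), the S,S ligand being the one that gives S in this reaction type.

Step 7
Reactants: 12 tert-butyl (2R)-4-(ethylsulfanyl)-2-hydroxy-2-methyl-4-oxobutanoate
Product: 13 tert-butyl (2R)-2-hydroxy-2-methyl-4-oxobutanoate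
Conditions: Et3SiH, 10% Pd/C, acetone, 23 °C
Reagents that add atoms: none
Why: Fukuyama reduction turns the thioester into the aldehyde (C8) without touching the tert-butyl ester or the tertiary alcohol.

Step 8
Reactants: 7 (5R)-3-(bromomethyl)-5-{3-[(tert-butyldimethylsilyl)oxy]prop-1-yn-1-yl}furan-2(5H)-one; 13 tert-butyl (2R)-2-hydroxy-2-methyl-4-oxobutanoate
Product: 14 tert-butyl (2R,4R)-4-[(2R,3S)-2-{3-[(tert-butyldimethylsilyl)oxy]prop-1-yn-1-yl}-4-methylidene-5-oxooxolan-3-yl]-2,4-dihydroxy-2-methylbutanoate
Conditions: Zn dust, THF/sat. aq. NH4Cl, 0 → 23 °C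
Reagents that add atoms: none
Why: zinc Barbier allylation with an alpha-(bromomethyl)butenolide, in which the allylzinc should react at its gamma carbon C7 on the face anti to the C6 alkynyl group (trans lactone, sets C7) through a chair-like Zimmerman–Traxler transition state whose ring-fixed E-type allyl geometry puts the aldehyde chain equatorial (sets C8, O8 syn to C11 along C6–C7–C8–C9) and regenerates the exocyclic methylene.

Step 9
Reactants: 14 tert-butyl (2R,4R)-4-[(2R,3S)-2-{3-[(tert-butyldimethylsilyl)oxy]prop-1-yn-1-yl}-4-methylidene-5-oxooxolan-3-yl]-2,4-dihydroxy-2-methylbutanoate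
Product: 15 tert-butyl (2R,4R)-4-{[(2E)-but-2-enoyl]oxy}-4-[(2R,3S)-2-{3-[(tert-butyldimethylsilyl)oxy]prop-1-yn-1-yl}-4-methylidene-5-oxooxolan-3-yl]-2-hydroxy-2-methylbutanoate
Conditions: (E)-crotonic anhydride, DMAP (0.2 equiv), Et3N, CH2Cl2, 0 °C
Reagents that add atoms: (E)-but-2-enoic anhydride C/C=C/C(=O)OC(=O)/C=C/C
Why: DMAP-catalysed acylation of the secondary C8 alcohol with the anhydride avoids a ketene pathway and so keeps the E alkene; the tertiary C10 alcohol is too hindered to react.

Step 10
Reactants: 15 tert-butyl (2R,4R)-4-{[(2E)-but-2-enoyl]oxy}-4-[(2R,3S)-2-{3-[(tert-butyldimethylsilyl)oxy]prop-1-yn-1-yl}-4-methylidene-5-oxooxolan-3-yl]-2-hydroxy-2-methylbutanoate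
Product: 16 (2R,4R)-4-{[(2E)-but-2-enoyl]oxy}-2-hydroxy-4-[(2R,3S)-2-(3-hydroxyprop-1-yn-1-yl)-4-methylidene-5-oxooxolan-3-yl]-2-methylbutanoic acid
Conditions: TFA/CH2Cl2/H2O (9:9:1), 0 → 23 °C
Reagents that add atoms: none
Why: acidolysis removes the tert-butyl ester (as isobutene) and the primary silyl ether in one operation, while crotonate, lactone and alkyne should be stable to aqueous trifluoroacetic acid at room temperature.

Step 11
Reactants: 16 (2R,4R)-4-{[(2E)-but-2-enoyl]oxy}-2-hydroxy-4-[(2R,3S)-2-(3-hydroxyprop-1-yn-1-yl)-4-methylidene-5-oxooxolan-3-yl]-2-methylbutanoic acid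
Product: 17 (2R,4R)-4-{[(2E)-but-2-enoyl]oxy}-2-hydroxy-4-{(2R,3S)-2-[(1Z)-3-hydroxy-2-(tributylstannyl)prop-1-en-1-yl]-4-methylidene-5-oxooxolan-3-yl}-2-methylbutanoic acid
Conditions: [Cp*RuCl]4 (2.5 mol%), Bu3SnH (slow addition), CH2Cl2, 23 °C
Reagents that add atoms: tributylstannane CCCC[SnH](CCCC)CCCC
Why: hydroxyl-directed ruthenium-catalysed trans-hydrostannation of a propargylic alcohol should deliver tin to C4 (the alkyne carbon next to the free C15 hydroxyl) and hydrogen to C5 from the opposite side, which fixes the C4=C5 geometry with tin cis to C6.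

Step 12
Reactants: 17 (2R,4R)-4-{[(2E)-but-2-enoyl]oxy}-2-hydroxy-4-{(2R,3S)-2-[(1Z)-3-hydroxy-2-(tributylstannyl)prop-1-en-1-yl]-4-methylidene-5-oxooxolan-3-yl}-2-methylbutanoic acid
Product: 18 ten-membered macrolactone stannane (C1 carboxyl esterified with the C15 oxygen)
Conditions: 2-methyl-6-nitrobenzoic anhydride (MNBA), DMAP, Et3N, CH2Cl2, slow addition of 17 to 1 mM, 23 °C
Reagents that add atoms: none
Why: Shiina macrolactonization (mixed anhydride, acyl transfer by DMAP) under high dilution closes the ten-membered lactone between the C1 acid and the primary allylic C15 hydroxyl; the tertiary C10 hydroxyl is too hindered to compete.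

Step 13
Reactants: 18 ten-membered macrolactone stannane
Product: 19 C10 triethylsilyl ether of the macrolactone stannane
Conditions: TESOTf, 2,6-lutidine, CH2Cl2, −78 °C
Reagents that add atoms: triethylsilyl trifluoromethanesulfonate CC[Si](CC)(CC)OS(=O)(=O)C(F)(F)F
Why: silylation of the tertiary alcohol with a silyl triflate, done before any ketone is present, removes the alkoxide that could trigger crotonate migration in the key step.

Step 14
Reactants: 19 C10 triethylsilyl ether of the macrolactone stannane
Product: 20 4-acetyl macrolactone (key-step substrate)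
Conditions: AcCl, Pd2(dba)3 (5 mol%), P(2-furyl)3 (20 mol%), THF, 50 °C
Reagents that add atoms: acetyl chloride CC(Cl)=O
Why: Stille acylation of an alkenylstannane with an acid chloride proceeds with retention of alkene geometry, so the acetyl group (C3 and C2) should end up cis to C6.

Step 15
Reactants: 20 4-acetyl macrolactone (key-step substrate)
Product: 23 CNP0225232.1 (target), via macrocyclic 1,3-diketone 21 (not isolated), via bridged hemiketal 22 (not isolated)
Conditions: LiHMDS (1.3 equiv), THF, −78 → −20 °C; then 2 M aq. HCl, THF, 23 °C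
Reagents that add atoms: none
Why: Proposed new method: LiHMDS should deprotonate the C2 methyl of the acetyl group kinetically, and the lithium enolate should add to the macrolactone carbonyl C1 through a six-membered transition state (C2–C3–C4–C15–O–C1); the bicyclic tetrahedral intermediate then collapses with loss of the C15 alkoxide, so the ten-membered lactone is exchanged for the ten-membered carbocycle as the enolate of 1,3-diketone 21 (C1–C2 bond) and the CH2OH of the target is released as the leaving group. The closest known reaction type is the Baker–Venkataraman rearrangement (base-induced O-to-C acyl transfer of an acyloxy ketone to a 1,3-diketone) followed by the classical acid-mediated cyclodehydration of an alpha'-hydroxy 1,3-diketone to a 3(2H)-furanone; what lacks precedent is the transannular setting, in which the migrating acyl group is part of the same ring. The carbocycle therefore closes by a 6-exo-trig addition and ring exchange and not by a direct ten-membered cyclization, and once the acid quench has removed the silyl group the furanone closes by 5-exo-trig attack of the C10 hydroxyl on the C3 carbonyl (hemiketal 22) and loss of water (O–C3 bond). No stereocentre is created: C6, C7, C8 and C10 are untouched, the C4=C5 geometry is carried over and becomes the cis ring alkene, and the hemiketal centre is dictated by the bridge and then destroyed. The step needs enolization at C2 and not at C6 or C15 (kinetic deprotonation of the methyl ketone at −78 °C), attack at C1 and not at the butyrolactone or crotonate carbonyls (only C1 is reachable through a six-membered transition state), and cyclodehydration through O10/C3 and not O15/C1 (five-membered ring on a gem-disubstituted carbon, with the six-membered alternative reversible in aqueous acid).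

**Compound list**
1 | tert-butyldimethyl(prop-2-yn-1-yloxy)silane | C#CCO[Si](C)(C)C(C)(C)C | starting material
2 | acrolein (prop-2-enal) | C=CC=O | starting material
3 | rac-6-[(tert-butyldimethylsilyl)oxy]hex-1-en-4-yn-3-ol | C=CC(O)C#CCO[Si](C)(C)C(C)(C)C | intermediate
4 | (3R)-6-[(tert-butyldimethylsilyl)oxy]hex-1-en-4-yn-3-ol | C=C[C@@H](O)C#CCO[Si](C)(C)C(C)(C)C | intermediate
5 | 2-(bromomethyl)prop-2-enoic acid | C=C(CBr)C(=O)O | starting material
6 | (3R)-6-[(tert-butyldimethylsilyl)oxy]hex-1-en-4-yn-3-yl 2-(bromomethyl)prop-2-enoate | C=C[C@@H](OC(=O)C(=C)CBr)C#CCO[Si](C)(C)C(C)(C)C | intermediate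
7 | (5R)-3-(bromomethyl)-5-{3-[(tert-butyldimethylsilyl)oxy]prop-1-yn-1-yl}furan-2(5H)-one | O=C1O[C@H](C=C1CBr)C#CCO[Si](C)(C)C(C)(C)C | intermediate
8 | S-ethyl ethanethioate | CC(=O)SCC | starting material
9 | {[1-(ethylsulfanyl)ethenyl]oxy}trimethylsilane | C=C(O[Si](C)(C)C)SCC | intermediate
10 | tert-butyl 2-oxopropanoate (tert-butyl pyruvate) | CC(=O)C(=O)OC(C)(C)C | starting material
11 | tert-butyl (2R)-4-(ethylsulfanyl)-2-methyl-4-oxo-2-[(trimethylsilyl)oxy]butanoate (not isolated) | CC(C)(C)OC(=O)[C@@](C)(CC(=O)SCC)O[Si](C)(C)C | intermediate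
12 | tert-butyl (2R)-4-(ethylsulfanyl)-2-hydroxy-2-methyl-4-oxobutanoate | CC(C)(C)OC(=O)[C@@](C)(CC(=O)SCC)O | intermediate
13 | tert-butyl (2R)-2-hydroxy-2-methyl-4-oxobutanoate | CC(C)(C)OC(=O)[C@@](C)(CC=O)O | intermediate
14 | tert-butyl (2R,4R)-4-[(2R,3S)-2-{3-[(tert-butyldimethylsilyl)oxy]prop-1-yn-1-yl}-4-methylidene-5-oxooxolan-3-yl]-2,4-dihydroxy-2-methylbutanoate | C=C1C(=O)O[C@@H](C#CCO[Si](C)(C)C(C)(C)C)[C@@H]1[C@H](O)C[C@@](C)(O)C(=O)OC(C)(C)C | intermediate
15 | tert-butyl (2R,4R)-4-{[(2E)-but-2-enoyl]oxy}-4-[(2R,3S)-2-{3-[(tert-butyldimethylsilyl)oxy]prop-1-yn-1-yl}-4-methylidene-5-oxooxolan-3-yl]-2-hydroxy-2-methylbutanoate | C=C1C(=O)O[C@@H](C#CCO[Si](C)(C)C(C)(C)C)[C@@H]1[C@H](OC(=O)/C=C/C)C[C@@](C)(O)C(=O)OC(C)(C)C | intermediate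
16 | (2R,4R)-4-{[(2E)-but-2-enoyl]oxy}-2-hydroxy-4-[(2R,3S)-2-(3-hydroxyprop-1-yn-1-yl)-4-methylidene-5-oxooxolan-3-yl]-2-methylbutanoic acid | C=C1C(=O)O[C@@H](C#CCO)[C@@H]1[C@H](OC(=O)/C=C/C)C[C@@](C)(O)C(=O)O | intermediate
17 | (2R,4R)-4-{[(2E)-but-2-enoyl]oxy}-2-hydroxy-4-{(2R,3S)-2-[(1Z)-3-hydroxy-2-(tributylstannyl)prop-1-en-1-yl]-4-methylidene-5-oxooxolan-3-yl}-2-methylbutanoic acid | C=C1C(=O)O[C@@H](/C=C(/CO)[Sn](CCCC)(CCCC)CCCC)[C@@H]1[C@H](OC(=O)/C=C/C)C[C@@](C)(O)C(=O)O | intermediate
18 | ten-membered macrolactone stannane: lactone of 17 between the C1 carboxyl and the C15 oxygen (ring O15–C15–C4=C5–C6–C7–C8–C9–C10–C1), fused at C6–C7 to the alpha-methylene butyrolactone; Bu3Sn on C4 cis to C6; 8-O-(E)-crotonate; free 10-OH; 6R,7S,8R,10R | C=C1C(=O)O[C@H]2/C=C(/COC(=O)[C@@](C)(C[C@@H](OC(=O)/C=C/C)[C@H]12)O)[Sn](CCCC)(CCCC)CCCC | intermediate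
19 | C10 triethylsilyl ether of 18; 6R,7S,8R,10R | C=C1C(=O)O[C@H]2/C=C(/COC(=O)[C@@](C)(C[C@@H](OC(=O)/C=C/C)[C@H]12)O[Si](CC)(CC)CC)[Sn](CCCC)(CCCC)CCCC | intermediate
20 | 4-acetyl macrolactone: as 19 with acetyl (C3, C2) on C4 in place of tin, acetyl cis to C6; 6S,7S,8R,10R (C6 descriptor changes by priority only) | C=C1C(=O)O[C@H]2/C=C(/COC(=O)[C@@](C)(C[C@@H](OC(=O)/C=C/C)[C@H]12)O[Si](CC)(CC)CC)C(C)=O | intermediate
21 | macrocyclic 1,3-diketone (not isolated): ten-membered carbocycle C1–C10 with C1 and C3 ketones, cis C4=C5, free C15H2OH on C4, 10-OSiEt3; 6S,7S,8R,10R | C=C1C(=O)O[C@H]2/C=C(/CO)C(=O)CC(=O)[C@@](C)(C[C@@H](OC(=O)/C=C/C)[C@H]12)O[Si](CC)(CC)CC | intermediate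
22 | bridged hemiketal (not isolated): 3-hydroxy-3,10-epoxy form of desilylated 21; 3R,6S,7S,8R,10R | C=C1C(=O)O[C@H]2/C=C(/CO)[C@@]3(O)CC(=O)[C@@](C)(C[C@@H](OC(=O)/C=C/C)[C@H]12)O3 | intermediate
23 | CNP0225232.1; 6S,7S,8R,10R | C=C1C(=O)O[C@H]2/C=C(/CO)C3=CC(=O)[C@@](C)(C[C@@H](OC(=O)/C=C/C)[C@H]12)O3 | target

**Totals**
Total steps: 15. Longest linear sequence: 12 steps (steps 1–4, then 8–15); steps 5–7 form the second branch.

**Steps most likely to fail**

Step 15 (Proposed new method). The enolate may fail to add to the hindered, silyloxy-substituted lactone carbonyl, or it may be consumed by conjugate addition to the methylene lactone or by proton transfer before the acyl transfer occurs. The fallback uses known chemistry, sets out from 17 and returns to the route at 23. It builds the C1–C2–C3 unit by chain extension of the acid and closes the ring at C3–C4 by a palladium-catalysed ketone synthesis. Persilylation of 17 (TESCl, imidazole, DMF) should give the tris(triethylsilyl) derivative F1, whose silyl ester is hydrolysed on aqueous NaHCO3/MeOH work-up to the bis(triethylsilyl) ether acid F2. Activation with carbonyldiimidazole and C-acylation of Mg(O2CCH2COSEt)2 (Masamune-type homologation, with loss of CO2) should give the beta-keto thioester F3. Intramolecular Liebeskind–Srogl coupling of the thioester with the C4 stannane (Pd2(dba)3, P(2-furyl)3, CuO2PPh2, THF, high dilution), the thioester relative of the acid chloride/vinylstannane macrocyclic ketone synthesis, should give the macrocyclic 1,3-diketone bis(triethylsilyl) ether F4. Aqueous HCl in THF then removes both silyl groups and effects the same cyclodehydration as in step 15, giving 23.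

Step 12. Ring strain in the ten-membered lactone (E-type ring alkene, trans-fused butyrolactone, bulky stannyl group) may slow ring closure so that intermolecular esterification to dimers and oligomers takes over. The fallback sets out from 17 and returns at 18: a Mitsunobu macrolactonization (PPh3, DIAD, toluene, high dilution) activates the primary allylic C15 hydroxyl instead of the hindered alpha-hydroxy acid and lets the carboxylate close the ring by displacement at C15. It leads to 18 directly and no new compound arises (F0).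

Step 14. Transmetalation of the crowded, alpha-substituted vinylstannane may be too slow, so that protodestannylation or loss of the alkene geometry competes. The fallback sets out from 19 and returns at 20, with the coupling roles reversed. Iododestannylation (I2, CH2Cl2, 0 °C, retention) should give the C4 vinyl iodide F5. Stille coupling of F5 with the unhindered tributyl(1-ethoxyvinyl)stannane (Pd(PPh3)4, toluene, 80 °C) should give the C4 1-ethoxyvinyl diene F6. Brief treatment with 0.1 M HCl in THF at 0 °C hydrolyses the enol ether to 20 while the tertiary silyl ether survives.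

Further compounds
F1 | step 15 | tris(triethylsilyl) derivative of 17 (C15–O, C10–O and carboxyl silylated; not isolated) | C=C1C(=O)O[C@@H](/C=C(/CO[Si](CC)(CC)CC)[Sn](CCCC)(CCCC)CCCC)[C@@H]1[C@H](OC(=O)/C=C/C)C[C@@](C)(O[Si](CC)(CC)CC)C(=O)O[Si](CC)(CC)CC
F2 | step 15 | bis(triethylsilyl) ether acid (C15–OSiEt3, C10–OSiEt3, free C1 acid) | C=C1C(=O)O[C@@H](/C=C(/CO[Si](CC)(CC)CC)[Sn](CCCC)(CCCC)CCCC)[C@@H]1[C@H](OC(=O)/C=C/C)C[C@@](C)(O[Si](CC)(CC)CC)C(=O)O
F3 | step 15 | beta-keto thioester (C1 ketone, C2H2, C3 S-ethyl thioester) | C=C1C(=O)O[C@@H](/C=C(/CO[Si](CC)(CC)CC)[Sn](CCCC)(CCCC)CCCC)[C@@H]1[C@H](OC(=O)/C=C/C)C[C@@](C)(O[Si](CC)(CC)CC)C(=O)CC(=O)SCC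
F4 | step 15 | macrocyclic 1,3-diketone bis(triethylsilyl) ether (15-O-silyl analogue of 21) | C=C1C(=O)O[C@H]2/C=C(/CO[Si](CC)(CC)CC)C(=O)CC(=O)[C@@](C)(C[C@@H](OC(=O)/C=C/C)[C@H]12)O[Si](CC)(CC)CC
F0 | step 12 | none | none
F5 | step 14 | C4 vinyl iodide (tin of 19 replaced by iodine, iodine cis to C6) | C=C1C(=O)O[C@H]2/C=C(/COC(=O)[C@@](C)(C[C@@H](OC(=O)/C=C/C)[C@H]12)O[Si](CC)(CC)CC)I
F6 | step 14 | C4 1-ethoxyvinyl diene (ethyl enol ether of 20) | C=C1C(=O)O[C@H]2/C=C(/COC(=O)[C@@](C)(C[C@@H](OC(=O)/C=C/C)[C@H]12)O[Si](CC)(CC)CC)C(=C)OCC
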